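The leftover I wanted from this flask was substrate: how much of it stands unreacted once the coupling partner's turnovers are counted.

substrate 20 mM; coupling partner 26.0 mM; second reagent 30.0 mM; capture agent 6.00 mM; protic impurity 20.0 mM; time 12 h

    substrate + coupling partner → open intermediate (k1 = 0.0149 M⁻¹ s⁻¹)
    coupling partner → decomposed reagent (k2 = 4.86 × 10⁻⁴ s⁻¹)
    second reagent + open intermediate → target (k3 = 0.0225 M⁻¹ s⁻¹)
    coupling partner + protic impurity → quenched reagent (k4 = 0.00274 M⁻¹ s⁻¹)
    open intermediate + capture agent → trapped intermediate (k5 = 0.00566 M⁻¹ s⁻¹)

- conversion of substrate at 12 h
- amount of target at 12 h, in percent of the substrate charged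

I began with the coupling partner's clock. With the protic impurity held at its charge, steps 2 and 4 together remove it at 5.41 × 10⁻⁴ s⁻¹. That is a time constant of 0.514 h even without substrate, and 12 h is 23.3 such constants. So I reckoned by shares, not by time. My quantity was the break-even substrate level, the substrate concentration at which step 1 takes coupling partner as fast as steps 2 and 4 together: 36.3 mM. The share reaching substrate is the substrate level over that level plus break-even.

In the first instants, decomposition used coupling partner 1.6 times as fast as step 1, and the share was 35.5%. On the whole charge that would take 9.24 mM of substrate. But substrate falls, so in the middle I took its mean, 15.4 mM. The share became 29.8%, which on the whole charge gave an estimate of 7.74 mM, a conversion of 38.7%. For the open intermediate I set its half-life of 0.29 h by step 3 alone against 5.7 h by step 5 alone, and the charged amounts gave a share to target of 95.2%. For the end I therefore expected substrate left over, with the coupling partner as limiting reagent, and target at 36.8% of the substrate charged.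

The forecast said “The coupling partner is the limiter” and gave 39.4% and 37.4%, a conversion slightly above mine.

The simulated flask gave 39.4% conversion and 37.3% target, so 30.3% of the coupling partner's charge reached substrate, against my 29.8%. The neighbouring flask, charged with 50 mM of substrate, has the same break-even level, 36.3 mM. Its starting share is 57.9%, and a first pass gives an estimate of 15.1 mM. The mean substrate is then 42.5 mM, and the second pass gives 14.0 mM, a conversion of 28.0%. The simulation of that neighbouring flask gave 28.1% conversion and 26.5% target.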